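## Retrosynthetic overview

1. Target 21 ⇒ protected chalcone 20 (one acid step removes four MOM groups and one TBS group) ⇒ Claisen–Schmidt condensation of methyl ketone 17 with aldehyde 18 (ring B).
2. 17 ⇒ E-selective olefin cross-metathesis (C5=C6) of the (S)-3,3-diarylpropene 9 with the (R)-homoallylic silyl ether 16.
3. 9 ⇒ new catalytic enantioselective aromatic Claisen rearrangement of aryl cinnamyl ether 7 (forms the ring A–C7 bond, sets 7S) ⇒ Mitsunobu union of phenol 2 with cinnamyl alcohol 6.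
4. 16 ⇒ Brown allylation of aldehyde 13 (sets 3R).
5. No ring is built: all four benzene rings are bought (ring A in 1, the C7 aryl in 3, the C1 aryl in 10, ring B in 18).

Assumption: the side chain is numbered as a diarylheptanoid (C1 and C7 carry the aryl groups, C3 the hydroxyl, C7 sits on ring A), which makes the target 7S,3R; the catalyst enantiomer that gives (S)-9 in the new step 5 is chosen by trial.

## Route

Step 1
Reactants: 1 1-(2,4-dihydroxy-6-methoxyphenyl)ethan-1-one
Product: 2 1-[2-hydroxy-6-methoxy-4-(methoxymethoxy)phenyl]ethan-1-one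
Conditions: MOMCl (1.1 equiv), i-Pr2NEt, CH2Cl2, 0 °C to rt
Reagents that add atoms: chloromethyl methyl ether, COCCl
Why: Williamson-type O-alkylation in which the 2-OH is tied up in the hydrogen bond to the acetyl group, so only the 4-OH reacts.

Step 2
Reactants: 3 methyl (2E)-3-(4-hydroxyphenyl)prop-2-enoate
Product: 4 methyl (2E)-3-[4-(methoxymethoxy)phenyl]prop-2-enoate
Conditions: MOMCl, i-Pr2NEt, CH2Cl2, 0 °C to rt
Reagents that add atoms: chloromethyl methyl ether, COCCl
Why: Standard phenol protection by O-alkylation that leaves the ester and the E olefin untouched.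

Step 3
Reactants: 4 methyl (2E)-3-[4-(methoxymethoxy)phenyl]prop-2-enoate
Product: 6 (2E)-3-[4-(methoxymethoxy)phenyl]prop-2-en-1-ol, via enal 5 (not isolated)
Conditions: i-Bu2AlH (2.5 equiv), CH2Cl2, −78 to 0 °C; aq. potassium sodium tartrate
Reagents that add atoms: none
Why: Hydride reduction of the conjugated ester by 1,2-addition through the aldehyde to the allylic alcohol, without touching the olefin or the acetal.

Step 4
Reactants: 2 1-[2-hydroxy-6-methoxy-4-(methoxymethoxy)phenyl]ethan-1-one; 6 (2E)-3-[4-(methoxymethoxy)phenyl]prop-2-en-1-ol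
Product: 7 1-[2-methoxy-4-(methoxymethoxy)-6-{[(2E)-3-[4-(methoxymethoxy)phenyl]prop-2-en-1-yl]oxy}phenyl]ethan-1-one
Conditions: PPh3, DIAD, THF, 0 °C to rt
Reagents that add atoms: none
Why: Mitsunobu etherification in which the primary allylic alcohol is activated as its oxyphosphonium salt and displaced by the acidic chelated phenol, tethering the cinnamyl unit to O-2, the only oxygen from which a [3,3] shift must land on C-3.

Step 5
Reactants: 7 1-[2-methoxy-4-(methoxymethoxy)-6-{[(2E)-3-[4-(methoxymethoxy)phenyl]prop-2-en-1-yl]oxy}phenyl]ethan-1-one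
Product: 9 1-[2-hydroxy-6-methoxy-4-(methoxymethoxy)-3-{(1S)-1-[4-(methoxymethoxy)phenyl]prop-2-en-1-yl}phenyl]ethan-1-one, via Claisen dienone 8 (not isolated)
Conditions: N,N'-bis[trans-2-(2,5-diphenyl-1H-pyrrol-1-yl)cyclohexyl]guanidinium tetrakis[3,5-bis(trifluoromethyl)phenyl]borate (20 mol%; single enantiomer, chosen for the S phenol 9), hexanes/CH2Cl2 4:1, 40 °C, 72 h
Reagents that add atoms: none
Why: Proposed new method: a catalytic enantioselective, rearomatising aromatic Claisen rearrangement ([3,3]-sigmatropic shift) in which the C2-symmetric guanidinium ion donates two N–H hydrogen bonds to the ether oxygen and the ortho-acetyl oxygen of 7, stabilising the aryloxide-like negative charge of a polarised chair transition state while the 4-alkoxycinnamyl fragment carries the matching positive charge and stacks on a phenylpyrrole wall of the catalyst, so that the barrier falls well below that of the thermal background (about 180 °C) and the allyl terminus is delivered to one face of C-3 only, forming the ring A–C7 bond and setting C7 as S; C-3 is the only open ortho carbon and the catalyst occupies the acetyl side, so dienone 8 forms regiospecifically and tautomerises to phenol 9, whose internally hydrogen-bonded carbonyl binds the catalyst only weakly and allows turnover; the closest known reaction types are the guanidinium-catalysed enantioselective Claisen rearrangement of ester-substituted allyl vinyl ethers and chiral Lewis acid-catalysed dearomative Claisen rearrangements of ortho-carbonyl aryl allyl ethers, neither of which has been shown for a rearomatising aryl ether that creates its stereocentre at the allyl terminus.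

Step 6
Reactants: 10 methyl 3-(4-hydroxyphenyl)propanoate
Product: 11 methyl 3-[4-(methoxymethoxy)phenyl]propanoate
Conditions: MOMCl, i-Pr2NEt, CH2Cl2, 0 °C to rt
Reagents that add atoms: chloromethyl methyl ether, COCCl
Why: Standard phenol protection by O-alkylation.

Step 7
Reactants: 11 methyl 3-[4-(methoxymethoxy)phenyl]propanoate
Product: 13 3-[4-(methoxymethoxy)phenyl]propanal, via aluminium hemiacetal 12 (not isolated)
Conditions: i-Bu2AlH (1.05 equiv), CH2Cl2, −78 °C; MeOH, then aq. potassium sodium tartrate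
Reagents that add atoms: none
Why: Partial ester reduction in which the tetrahedral aluminium hemiacetal is stable at −78 °C and releases the aldehyde only on work-up.

Step 8
Reactants: 13 3-[4-(methoxymethoxy)phenyl]propanal
Product: 15 (3R)-1-[4-(methoxymethoxy)phenyl]hex-5-en-3-ol, via borinate ester 14 (not isolated)
Conditions: allylbis(isopinocampheyl)borane of the (+)-α-pinene series (1.3 equiv, salt-free pentane solution), Et2O, −78 °C; then 3 M NaOH, 30% H2O2, 0 °C to rt
Reagents that add atoms: allylbis[(1R,2S,3R,5R)-2,6,6-trimethylbicyclo[3.1.1]heptan-3-yl]borane, C=CCB([C@@H]1C[C@@H]2C[C@H]([C@H]1C)C2(C)C)[C@@H]1C[C@@H]2C[C@H]([C@H]1C)C2(C)C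
Why: Brown allylboration, whose chair Zimmerman–Traxler transition state delivers the allyl group of the (+)-α-pinene-derived reagent to the Si face of the aldehyde and so sets the carbinol centre (later C3) as R.

Step 9
Reactants: 15 (3R)-1-[4-(methoxymethoxy)phenyl]hex-5-en-3-ol
Product: 16 tert-butyl{[(3R)-1-[4-(methoxymethoxy)phenyl]hex-5-en-3-yl]oxy}dimethylsilane
Conditions: TBSCl, imidazole, DMF, rt
Reagents that add atoms: tert-butyldimethylsilyl chloride, CC(C)(C)[Si](C)(C)Cl
Why: Routine silylation of a secondary alcohol that does not touch the stereocentre.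

Step 10
Reactants: 9 1-[2-hydroxy-6-methoxy-4-(methoxymethoxy)-3-{(1S)-1-[4-(methoxymethoxy)phenyl]prop-2-en-1-yl}phenyl]ethan-1-one; 16 tert-butyl{[(3R)-1-[4-(methoxymethoxy)phenyl]hex-5-en-3-yl]oxy}dimethylsilane
Product: 17 1-[3-{(1S,2E,5R)-5-[(tert-butyldimethylsilyl)oxy]-1,7-bis[4-(methoxymethoxy)phenyl]hept-2-en-1-yl}-2-hydroxy-6-methoxy-4-(methoxymethoxy)phenyl]ethan-1-one
Conditions: 16 (3 equiv), second-generation Hoveyda–Grubbs catalyst RuCl2(H2IMes)(=CH-C6H4-2-O-i-Pr) (10 mol%), 1,4-benzoquinone (20 mol%), CH2Cl2, 40 °C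
Reagents that add atoms: none
Why: Olefin cross-metathesis in which the unhindered homoallylic ether, used in excess, loads onto ruthenium and the bulky 3,3-diarylpropene reacts only in the cross sense to give the thermodynamically favoured E olefin (C5=C6), while benzoquinone suppresses ruthenium hydride isomerisation so that C7 and C3 are untouched.

Step 11
Reactants: 17 1-[3-{(1S,2E,5R)-5-[(tert-butyldimethylsilyl)oxy]-1,7-bis[4-(methoxymethoxy)phenyl]hept-2-en-1-yl}-2-hydroxy-6-methoxy-4-(methoxymethoxy)phenyl]ethan-1-one; 18 4-(methoxymethoxy)benzaldehyde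
Product: 20 (2E)-1-[3-{(1S,2E,5R)-5-[(tert-butyldimethylsilyl)oxy]-1,7-bis[4-(methoxymethoxy)phenyl]hept-2-en-1-yl}-2-hydroxy-6-methoxy-4-(methoxymethoxy)phenyl]-3-[4-(methoxymethoxy)phenyl]prop-2-en-1-one, via aldol adduct 19 (not isolated)
Conditions: 18 (1.5 equiv), KOH (10 equiv), EtOH/THF, rt, 36 h
Reagents that add atoms: none
Why: Claisen–Schmidt aldol condensation in which the methyl ketone enolate adds to the non-enolisable aldehyde and the aldol loses water to the E enone, the MOM and TBS ethers being stable to hydroxide and C7–H far too weakly acidic to epimerise.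

Step 12
Reactants: 20 (2E)-1-[3-{(1S,2E,5R)-5-[(tert-butyldimethylsilyl)oxy]-1,7-bis[4-(methoxymethoxy)phenyl]hept-2-en-1-yl}-2-hydroxy-6-methoxy-4-(methoxymethoxy)phenyl]-3-[4-(methoxymethoxy)phenyl]prop-2-en-1-one
Product: 21 (2E)-1-{2,4-dihydroxy-3-[(1S,2E,5R)-5-hydroxy-1,7-bis(4-hydroxyphenyl)hept-2-en-1-yl]-6-methoxyphenyl}-3-(4-hydroxyphenyl)prop-2-en-1-one (CNP0177199.3)
Conditions: HCl (3 M in MeOH), THF/MeOH, rt
Reagents that add atoms: none
Why: Acid-catalysed acetal exchange of the four MOM ethers and methanolysis of the TBS ether free all five hydroxyls under conditions that 2'-hydroxychalcones with an allylic C-3' substituent tolerate, and no stereocentre is involved.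

## Compound list

1 | 1-(2,4-dihydroxy-6-methoxyphenyl)ethan-1-one | COc1cc(O)cc(O)c1C(C)=O | starting material
2 | 1-[2-hydroxy-6-methoxy-4-(methoxymethoxy)phenyl]ethan-1-one | COCOc1cc(O)c(C(C)=O)c(OC)c1 | intermediate
3 | methyl (2E)-3-(4-hydroxyphenyl)prop-2-enoate | COC(=O)/C=C/c1ccc(O)cc1 | starting material
4 | methyl (2E)-3-[4-(methoxymethoxy)phenyl]prop-2-enoate | COCOc1ccc(/C=C/C(=O)OC)cc1 | intermediate
5 | (2E)-3-[4-(methoxymethoxy)phenyl]prop-2-enal | COCOc1ccc(/C=C/C=O)cc1 | intermediate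
6 | (2E)-3-[4-(methoxymethoxy)phenyl]prop-2-en-1-ol | COCOc1ccc(/C=C/CO)cc1 | intermediate
7 | 1-[2-methoxy-4-(methoxymethoxy)-6-{[(2E)-3-[4-(methoxymethoxy)phenyl]prop-2-en-1-yl]oxy}phenyl]ethan-1-one | COCOc1ccc(/C=C/COc2cc(OCOC)cc(OC)c2C(C)=O)cc1 | intermediate
8 | (6R)-2-acetyl-3-methoxy-5-(methoxymethoxy)-6-{(1R)-1-[4-(methoxymethoxy)phenyl]prop-2-en-1-yl}cyclohexa-2,4-dien-1-one | CC(=O)C1=C(OC)C=C(OCOC)[C@@H]([C@@H](C=C)c2ccc(OCOC)cc2)C1=O | intermediate
9 | 1-[2-hydroxy-6-methoxy-4-(methoxymethoxy)-3-{(1S)-1-[4-(methoxymethoxy)phenyl]prop-2-en-1-yl}phenyl]ethan-1-one | COc1cc(OCOC)c([C@@H](C=C)c2ccc(OCOC)cc2)c(O)c1C(C)=O | intermediate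
10 | methyl 3-(4-hydroxyphenyl)propanoate | COC(=O)CCc1ccc(O)cc1 | starting material
11 | methyl 3-[4-(methoxymethoxy)phenyl]propanoate | COCOc1ccc(CCC(=O)OC)cc1 | intermediate
12 | {1-methoxy-3-[4-(methoxymethoxy)phenyl]propoxy}bis(2-methylpropyl)aluminium | COCOc1ccc(CCC(OC)O[Al](CC(C)C)CC(C)C)cc1 | intermediate
13 | 3-[4-(methoxymethoxy)phenyl]propanal | COCOc1ccc(CCC=O)cc1 | intermediate
14 | (3R)-1-[4-(methoxymethoxy)phenyl]hex-5-en-3-yl bis[(1R,2S,3R,5R)-2,6,6-trimethylbicyclo[3.1.1]heptan-3-yl]borinate | C=CC[C@H](OB([C@@H]1C[C@@H]2C[C@H]([C@H]1C)C2(C)C)[C@@H]1C[C@@H]2C[C@H]([C@H]1C)C2(C)C)CCc1ccc(OCOC)cc1 | intermediate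
15 | (3R)-1-[4-(methoxymethoxy)phenyl]hex-5-en-3-ol | C=CC[C@H](O)CCc1ccc(OCOC)cc1 | intermediate
16 | tert-butyl{[(3R)-1-[4-(methoxymethoxy)phenyl]hex-5-en-3-yl]oxy}dimethylsilane | C=CC[C@H](O[Si](C)(C)C(C)(C)C)CCc1ccc(OCOC)cc1 | intermediate
17 | 1-[3-{(1S,2E,5R)-5-[(tert-butyldimethylsilyl)oxy]-1,7-bis[4-(methoxymethoxy)phenyl]hept-2-en-1-yl}-2-hydroxy-6-methoxy-4-(methoxymethoxy)phenyl]ethan-1-one | COc1cc(OCOC)c([C@@H](/C=C/C[C@H](O[Si](C)(C)C(C)(C)C)CCc2ccc(OCOC)cc2)c2ccc(OCOC)cc2)c(O)c1C(C)=O | intermediate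
18 | 4-(methoxymethoxy)benzaldehyde | COCOc1ccc(C=O)cc1 | starting material
19 | 1-[3-{(1S,2E,5R)-5-[(tert-butyldimethylsilyl)oxy]-1,7-bis[4-(methoxymethoxy)phenyl]hept-2-en-1-yl}-2-hydroxy-6-methoxy-4-(methoxymethoxy)phenyl]-3-hydroxy-3-[4-(methoxymethoxy)phenyl]propan-1-one (both carbinol epimers) | COc1cc(OCOC)c([C@@H](/C=C/C[C@H](O[Si](C)(C)C(C)(C)C)CCc2ccc(OCOC)cc2)c2ccc(OCOC)cc2)c(O)c1C(=O)CC(O)c1ccc(OCOC)cc1 | intermediate
20 | (2E)-1-[3-{(1S,2E,5R)-5-[(tert-butyldimethylsilyl)oxy]-1,7-bis[4-(methoxymethoxy)phenyl]hept-2-en-1-yl}-2-hydroxy-6-methoxy-4-(methoxymethoxy)phenyl]-3-[4-(methoxymethoxy)phenyl]prop-2-en-1-one | COc1cc(OCOC)c([C@@H](/C=C/C[C@H](O[Si](C)(C)C(C)(C)C)CCc2ccc(OCOC)cc2)c2ccc(OCOC)cc2)c(O)c1C(=O)/C=C/c1ccc(OCOC)cc1 | intermediate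
21 | (2E)-1-{2,4-dihydroxy-3-[(1S,2E,5R)-5-hydroxy-1,7-bis(4-hydroxyphenyl)hept-2-en-1-yl]-6-methoxyphenyl}-3-(4-hydroxyphenyl)prop-2-en-1-one | COc1cc(O)c([C@@H](/C=C/C[C@H](O)CCc2ccc(O)cc2)c2ccc(O)cc2)c(O)c1C(=O)/C=C/c1ccc(O)cc1 | target

## Step count and risk

Total step count: 12.
Longest linear sequence: 7 steps (steps 2, 3, 4, 5, 10, 11, 12 from 3; equally steps 6 to 12 from 10).

The three steps most likely to fail:

**Step 5 (the proposed new enantioselective Claisen rearrangement).** The catalyst may not accelerate the rearrangement enough, or may give low enantioselectivity. The fallback uses known chemistry, sets out from 7 and comes back at 9. Ether 7 is heated without catalyst (N,N-diethylaniline, 180 °C, sealed tube), the classical thermal aromatic Claisen rearrangement, which is ortho-selective for the same structural reason. This gives 9 as the racemate, that is together with its mirror image 1-[2-hydroxy-6-methoxy-4-(methoxymethoxy)-3-{(1R)-1-[4-(methoxymethoxy)phenyl]prop-2-en-1-yl}phenyl]ethan-1-one F1. The two are separated by preparative supercritical-fluid chromatography on an amylose tris(3,5-dimethylphenylcarbamate) phase. The S enantiomer 9 (assigned by circular dichroism and confirmed when 21 matches the natural product) re-enters at step 10. Stereocontrol thus moves from asymmetric catalysis to resolution.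

**Step 10 (cross-metathesis of the hindered 3,3-diarylpropene).** Low conversion or olefin migration is possible. The fallback sets out from 16, 18 and 2, comes back at 17, and replaces metathesis by a chirality-transferring sigmatropic shift.
- Wacker oxidation of 16 (PdCl2, CuCl, O2, DMF/H2O) gives (4R)-4-[(tert-butyldimethylsilyl)oxy]-6-[4-(methoxymethoxy)phenyl]hexan-2-one F2.
- Aldol addition of its kinetic enolate (LiN(i-Pr)2, THF, −78 °C) to 18 gives (5R)-5-[(tert-butyldimethylsilyl)oxy]-1-hydroxy-1,7-bis[4-(methoxymethoxy)phenyl]heptan-3-one F3.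
- Dehydration (MsCl, Et3N, CH2Cl2, 0 °C) gives (1E,5R)-5-[(tert-butyldimethylsilyl)oxy]-1,7-bis[4-(methoxymethoxy)phenyl]hept-1-en-3-one F4.
- Corey–Bakshi–Shibata reduction (BH3·SMe2, 10 mol% (S)-1-methyl-3,3-diphenyltetrahydro-1H,3H-pyrrolo[1,2-c][1,3,2]oxazaborole, THF, −20 °C) gives (1E,3R,5R)-5-[(tert-butyldimethylsilyl)oxy]-1,7-bis[4-(methoxymethoxy)phenyl]hept-1-en-3-ol F5.
- Mitsunobu etherification of F5 with phenol 2 (PPh3, DIAD, toluene, 0 °C, inversion) gives 1-[2-{[(1E,3S,5R)-5-[(tert-butyldimethylsilyl)oxy]-1,7-bis[4-(methoxymethoxy)phenyl]hept-1-en-3-yl]oxy}-6-methoxy-4-(methoxymethoxy)phenyl]ethan-1-one F6.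
- Thermal aromatic Claisen rearrangement of F6 (xylenes, 150 °C) through the chair transition state with the side chain equatorial transfers the C–O configuration to C7 (S) and forms the E olefin, which is 17 itself.

**Step 12 (global deprotection on the chalcone).** Acid may cyclise the 2'-hydroxychalcone to a flavanone or add methanol to the enone. The fallback sets out from 17 and comes back at 21, changing the order so that acid never meets the chalcone. Ketone 17 is deprotected first (HCl in MeOH, rt) to 1-{2,4-dihydroxy-3-[(1S,2E,5R)-5-hydroxy-1,7-bis(4-hydroxyphenyl)hept-2-en-1-yl]-6-methoxyphenyl}ethan-1-one F7. The Claisen–Schmidt condensation is then run on the free polyphenol with unprotected 4-hydroxybenzaldehyde (O=Cc1ccc(O)cc1) in 50% aq. KOH/EtOH (rt, 3 d), a known if lower-yielding way to polyhydroxychalcones. Careful neutralisation gives 21 directly.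

## Further compounds

F1 | step 5 | 1-[2-hydroxy-6-methoxy-4-(methoxymethoxy)-3-{(1R)-1-[4-(methoxymethoxy)phenyl]prop-2-en-1-yl}phenyl]ethan-1-one | COc1cc(OCOC)c([C@H](C=C)c2ccc(OCOC)cc2)c(O)c1C(C)=O
F2 | step 10 | (4R)-4-[(tert-butyldimethylsilyl)oxy]-6-[4-(methoxymethoxy)phenyl]hexan-2-one | CC(=O)C[C@H](O[Si](C)(C)C(C)(C)C)CCc1ccc(OCOC)cc1
F3 | step 10 | (5R)-5-[(tert-butyldimethylsilyl)oxy]-1-hydroxy-1,7-bis[4-(methoxymethoxy)phenyl]heptan-3-one (both C1 epimers) | COCOc1ccc(C(O)CC(=O)C[C@H](O[Si](C)(C)C(C)(C)C)CCc2ccc(OCOC)cc2)cc1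
F4 | step 10 | (1E,5R)-5-[(tert-butyldimethylsilyl)oxy]-1,7-bis[4-(methoxymethoxy)phenyl]hept-1-en-3-one | COCOc1ccc(/C=C/C(=O)C[C@H](O[Si](C)(C)C(C)(C)C)CCc2ccc(OCOC)cc2)cc1
F5 | step 10 | (1E,3R,5R)-5-[(tert-butyldimethylsilyl)oxy]-1,7-bis[4-(methoxymethoxy)phenyl]hept-1-en-3-ol | COCOc1ccc(/C=C/[C@H](O)C[C@H](O[Si](C)(C)C(C)(C)C)CCc2ccc(OCOC)cc2)cc1
F6 | step 10 | 1-[2-{[(1E,3S,5R)-5-[(tert-butyldimethylsilyl)oxy]-1,7-bis[4-(methoxymethoxy)phenyl]hept-1-en-3-yl]oxy}-6-methoxy-4-(methoxymethoxy)phenyl]ethan-1-one | COCOc1ccc(/C=C/[C@@H](Oc2cc(OCOC)cc(OC)c2C(C)=O)C[C@H](O[Si](C)(C)C(C)(C)C)CCc2ccc(OCOC)cc2)cc1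
F7 | step 12 | 1-{2,4-dihydroxy-3-[(1S,2E,5R)-5-hydroxy-1,7-bis(4-hydroxyphenyl)hept-2-en-1-yl]-6-methoxyphenyl}ethan-1-one | COc1cc(O)c([C@@H](/C=C/C[C@H](O)CCc2ccc(O)cc2)c2ccc(O)cc2)c(O)c1C(C)=O
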